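I froze one ratio.

| setting | south | south-west | eta | zeta |
|---|---|---|---|---|
| substrate | 2 M | 2 M | 2.0 M | 2.0 M |
| partner | 2.8 M | 2.8 M | 2.00 M | 2.00 M |
| temperature | −18 °C | −1 °C | 5 °C | −25 °C |
| remark | run made earlier | run made earlier |  |  |
| time |  |  | 3.0 min | 3.0 min |

- south (time / min: target / %, side product / %, substrate / %): 0.667: 1.6, 3.6, 95.7; 2.00: 4.5, 8.1, 87.3; 3.00: 5.5, 11.8, 82.7; 5.00: 7.5, 16.2, 75.5; 8.00: 9.9, 21.8, 68.3
- south-west (time / min: target / %, side product / %, substrate / %): 0.200: 2.2, 5.0, 93.6; 0.667: 5.8, 11.8, 80.6; 1.00: 8.9, 15.2, 75.9; 1.50: 11.7, 18.9, 69.8; 2.50: 16.2, 23.3, 60.8

(standard deviation of a reading: 0.5 percentage points)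

1. the flask with the highest share of target in all that became target or side product ("all alike" if they lie within 1.5 percentage points) (eta / zeta / all alike)
2. share of target in all that became target or side product, eta
3. share of target in all that became target or side product, zeta

- the earlier runs were read with a standard deviation of 0.5 percentage points
- a reading or a percentage of target counts all its forms, free or not

No run had varied partner, so I assumed that the side product takes two partner and the target one, and that side product per target grows in step with partner. The quantity to carry is then side product formed per target formed, per molar of partner present, a selectivity factor: the split. At its last reading south gave a ratio of 2.20 over a mean partner near 2.26 M, so the split read 0.972 /M. The target share is then one over one plus split times mean partner.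

I held the south split for zeta. With partner frozen at its charge, my reckoned floor for the zeta share was 34.0%. For a ceiling, I let zeta lose as much substrate as south had lost by the same time, since zeta is colder and has less partner, and I sent that loss entirely to side product. On that reckoning mean partner came to 1.65 M, which gave 38.3%.

For eta I scaled the last south-west ratio, 1.44, down to eta's partner charge. The ratio had fallen with warming, and eta is warmer still, so I took 49.3% as a floor. That floor stands above the zeta ceiling, so I chose eta.

The forecast said eta, with 49% for eta, level with my floor, and 31% for zeta, below my bracket, reasoning that the “side product therefore appears to revert to substrate”.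

The flask gave eta, with 54.8% in eta, above the floor, and 35.0% in zeta, inside the bracket.

    substrate + partner → target (k = 0.00130 /M/s, Ea = 59.0 kJ/mol)
    substrate + 2 partner → side product (k = 8.80 × 10⁻⁴ /M²/s, Ea = 52.0 kJ/mol)
    partner → decomposed reagent (k = 0.00260 /s, Ea = 91.0 kJ/mol)
    crystals ⇌ target, rate k4*(cs4 - [target]) while solid is left; crystals form when [target] > cs4 (solubility = 0.140 M, k = 0.250 /s)
    (constants at 5 °C)

The neighbour of zeta was charged with 0.80 M of partner, which is 0.400 equiv on substrate, at the same temperature and time. I put the same split on that charge, frozen as before, and the share came to 56.3%. Zeta's own floor was 34.0%, so cutting the partner should lift the share well above it. The neighbour gave 56.9%, with 94% of its partner left.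

(The earlier runs and the new flask come from a simulation with constants of no real substance; noise was put on by code.)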